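**Assumptions:** 4-pentyn-1-ol, triethyl phosphonoacetate, allyl bromide, isovaleryl chloride and (S)-4-benzyloxazolidinone are commercial. Epoxy aldehyde 11 and aldehyde 17 are used crude. The C6 (R) alcohol is assumed to be the major NHK diastereomer; this is the least certain stereochemical step.

## Retrosynthesis
1. The target is the α,β-epoxy aldehyde. It comes from the C14 primary alcohol by oxidation, after a C6 acetylation and TBS removal on the macrocycle.
2. The only ring formed is the 10-membered carbocycle, closed last by an intramolecular Nozaki–Hiyama–Kishi (NHK) coupling of an (E)-vinyl iodide at C5 with the C6 aldehyde. This fixes the E-C4=C5 alkene and the C6 alcohol.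
3. The acyclic precursor is cut at C7–C8 by an Evans syn aldol. It joins N-isovaleryl oxazolidinone (C6, C7 and the isopropyl group) to an epoxy aldehyde (C8 to C5). The aldol sets C7 and C8.
4. The epoxy aldehyde comes from Sharpless epoxidation of an (E)-2-allyl allylic alcohol, which sets C1 and C10, followed by oxidative cleavage of the allyl group. That alcohol comes from an HWE reaction between an allyl phosphonoacetate and a vinyl-iodide aldehyde, which in turn comes from 4-pentyn-1-ol by Negishi carboalumination.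

## Route

**Step 1**
Reactants: 1, pent-4-yn-1-ol
Product: 2, (E)-5-iodo-4-methylpent-4-en-1-ol (I cis to Me)
Conditions: Me3Al, Cp2ZrCl2 (cat.), ClCH2CH2Cl, 0 °C to rt; then I2, THF, –30 °C
Reagents that add atoms: trimethylaluminium, C[Al](C)C (adds CH3); iodine, II (adds I)
Why: Negishi carboalumination is a syn methylalumination of the terminal alkyne, with Me on the internal carbon and Al on the terminal one. I2 then replaces Al, giving the E-vinyl iodide with I cis to Me. NHK later replaces I by C6 with retention, so this becomes the ring E-alkene.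

**Step 2**
Reactants: 2
Product: 3, (E)-5-iodo-4-methylpent-4-enal
Conditions: DMP, NaHCO3, CH2Cl2, rt
Reagents that add atoms: none
Why: Dess–Martin oxidation of a primary alcohol; the vinyl iodide is untouched.

**Step 3**
Reactants: 4, triethyl phosphonoacetate; 5, allyl bromide
Product: 6, ethyl 2-(diethoxyphosphoryl)pent-4-enoate
Conditions: NaH (1.0 equiv), THF, 0 °C to rt
Reagents that add atoms: allyl bromide, C=CCBr (adds the allyl group, which becomes C9, C8 and a carbon later lost)
Why: Mono-alkylation of the stabilised phosphonate carbanion (SN2). This builds the C10/C14/C9/C8 unit.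

**Step 4**
Reactants: 3; 6
Product: 7, ethyl (2E,6E)-2-allyl-7-iodo-6-methylhepta-2,6-dienoate
Conditions: NaH, THF, 0 °C; add 3, rt
Reagents that add atoms: none
Why: Horner–Wadsworth–Emmons olefination gives the E-α-alkyl enoate, with the ester trans to C2 and C9 cis to C2. This is the geometry needed for the epoxide ring relationship in the target.

**Step 5**
Reactants: 7
Product: 8, (2E,6E)-2-allyl-7-iodo-6-methylhepta-2,6-dien-1-ol
Conditions: DIBAL-H (2.5 equiv), CH2Cl2, –78 °C
Reagents that add atoms: none (hydride only)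
Why: 1,2-reduction of the ester to the allylic alcohol; the vinyl iodide and the terminal alkene survive at –78 °C.

**Step 6**
Reactants: 8
Product: 9, [(2R,3R)-2-allyl-3-((E)-4-iodo-3-methylbut-3-en-1-yl)oxiran-2-yl]methanol
Conditions: Ti(OiPr)4, D-(–)-diethyl tartrate, t-BuOOH, 4 Å MS, CH2Cl2, –20 °C
Reagents that add atoms: tert-butyl hydroperoxide, CC(C)(C)OO (supplies the epoxide O)
Why: Sharpless asymmetric epoxidation is selective for the allylic-alcohol alkene and sets C1 and C10 by reagent control. D-(–)-DET gives the 2R,3R epoxide from this E-allylic alcohol.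

**Step 7**
Reactants: 9
Product: 10, TBS ether of 9
Conditions: TBSCl, imidazole, DMF, rt
Reagents that add atoms: TBSCl, CC(C)(C)[Si](C)(C)Cl
Why: Silylation of the primary alcohol blocks C14. It prevents lactol formation with the aldehyde in Step 8 and protects C14 through the NHK step.

**Step 8**
Reactants: 10
Product: 11, 2-[(2R,3R)-2-(TBSO-methyl)-3-((E)-4-iodo-3-methylbut-3-en-1-yl)oxiran-2-yl]acetaldehyde
Conditions: OsO4 (2 mol%), NaIO4, 2,6-lutidine, dioxane/H2O 3:1, rt
Reagents that add atoms: sodium periodate, O=I(=O)(=O)[O-].[Na+] (supplies the aldehyde O)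
Why: Lemieux–Johnson cleavage takes the unhindered monosubstituted alkene much faster than the deactivated vinyl iodide. The epoxide survives the buffered conditions, and the lost CH2 is formaldehyde.

**Step 9**
Reactants: 12, (S)-4-benzyloxazolidin-2-one; 13, isovaleryl chloride
Product: 14, (S)-4-benzyl-3-(3-methylbutanoyl)oxazolidin-2-one
Conditions: n-BuLi, THF, –78 °C; then 13
Reagents that add atoms: isovaleryl chloride, CC(C)CC(=O)Cl
Why: N-acylation of the lithiated oxazolidinone.

**Step 10**
Reactants: 14; 11
Product: 15, (S)-4-benzyl-3-{(2S,3R)-3-hydroxy-2-isopropyl-4-[(2R,3R)-2-(TBSO-methyl)-3-((E)-4-iodo-3-methylbut-3-en-1-yl)oxiran-2-yl]butanoyl}oxazolidin-2-one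
Conditions: Bu2BOTf, Et3N, CH2Cl2, –78 to 0 °C; then 11 at –78 °C; H2O2/MeOH/pH 7 buffer work-up
Reagents that add atoms: none
Why: Evans syn aldol through the Z-boron enolate and a Zimmerman–Traxler transition state. The (S)-benzyl auxiliary gives the 2S,3R syn adduct, which is C7 (S) and C8 (R) of the target.

**Step 11**
Reactants: 15
Product: 16, C8 acetate of 15
Conditions: Ac2O, Et3N, DMAP (cat.), CH2Cl2, 0 °C to rt
Reagents that add atoms: acetic anhydride, CC(=O)OC(C)=O
Why: Acylation of the secondary alcohol installs the C8 acetate of the target. It also blocks retro-aldol and lactolisation.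

**Step 12**
Reactants: 16
Product: 17, (2S,3R)-3-acetoxy-4-[(2R,3R)-oxiranyl]-2-isopropylbutanal (NHK precursor; full SMILES in the list)
Conditions: DIBAL-H (1.3 equiv), CH2Cl2, –78 °C; Rochelle salt work-up; use crude
Reagents that add atoms: none (hydride only)
Why: The activated N-acyl oxazolidinone is reduced to the aldehyde at –78 °C, and the auxiliary 12 is recovered. The acetate, epoxide, vinyl iodide and TBS ether survive at this temperature.

**Step 13**
Reactants: 17
Product: 18, (1R,3R,4R,5R,6E,10R)-1-(TBSO-methyl)-5-hydroxy-7-methyl-4-isopropyl-11-oxabicyclo[8.1.0]undec-6-en-3-yl acetate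
Conditions: CrCl2 (10 equiv), NiCl2 (0.5 equiv), DMF, rt, 2 mM, substrate added by syringe pump over 10 h
Reagents that add atoms: none
Why: Intramolecular Nozaki–Hiyama–Kishi coupling. The vinylchromium forms from the E-vinyl iodide with retention and adds chemoselectively to the aldehyde, closing the 10-membered ring. The C6 (R) centre is expected to arise from macrocycle conformational control with Felkin-type approach.

**Step 14**
Reactants: 18
Product: 19, (1R,3R,4S,5R,6E,10R)-1-(TBSO-methyl)-7-methyl-4-isopropyl-11-oxabicyclo[8.1.0]undec-6-ene-3,5-diyl diacetate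
Conditions: Ac2O, Et3N, DMAP (cat.), CH2Cl2, rt
Reagents that add atoms: acetic anhydride, CC(=O)OC(C)=O
Why: Acetylation of the allylic C6 alcohol with retention.

**Step 15**
Reactants: 19
Product: 20, diacetate-epoxy alcohol (C14 free CH2OH)
Conditions: HF·pyridine, pyridine, THF, 0 °C to rt
Reagents that add atoms: none (fluoride leaves as TBSF)
Why: Buffered fluoride removes the primary TBS ether. The acetates and the epoxide survive, and no new stereocentre is formed.

**Step 16**
Reactants: 20
Product: 21, target
Conditions: DMP, NaHCO3, CH2Cl2, rt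
Reagents that add atoms: none
Why: Dess–Martin oxidation of the primary epoxy alcohol to the epoxy aldehyde. C10 is quaternary, so the aldehyde cannot epimerise.

## Compound list
1 | pent-4-yn-1-ol | OCCCC#C | starting material
2 | (E)-5-iodo-4-methylpent-4-en-1-ol | OCCC/C(C)=C/I | intermediate
3 | (E)-5-iodo-4-methylpent-4-enal | O=CCC/C(C)=C/I | intermediate
4 | triethyl phosphonoacetate | CCOC(=O)CP(=O)(OCC)OCC | starting material
5 | allyl bromide | C=CCBr | starting material
6 | ethyl 2-(diethoxyphosphoryl)pent-4-enoate | CCOC(=O)C(CC=C)P(=O)(OCC)OCC | intermediate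
7 | ethyl (2E,6E)-2-allyl-7-iodo-6-methylhepta-2,6-dienoate | CCOC(=O)/C(CC=C)=C/CC/C(C)=C/I | intermediate
8 | (2E,6E)-2-allyl-7-iodo-6-methylhepta-2,6-dien-1-ol | OC/C(CC=C)=C/CC/C(C)=C/I | intermediate
9 | [(2R,3R)-2-allyl-3-((E)-4-iodo-3-methylbut-3-en-1-yl)oxiran-2-yl]methanol | OC[C@@]1(CC=C)O[C@@H]1CC/C(C)=C/I | intermediate
10 | TBS ether of 9 | CC(C)(C)[Si](C)(C)OC[C@@]1(CC=C)O[C@@H]1CC/C(C)=C/I | intermediate
11 | epoxy aldehyde (C8 CHO) | CC(C)(C)[Si](C)(C)OC[C@@]1(CC=O)O[C@@H]1CC/C(C)=C/I | intermediate
12 | (S)-4-benzyloxazolidin-2-one | O=C1N[C@@H](Cc2ccccc2)CO1 | starting material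
13 | isovaleryl chloride | CC(C)CC(=O)Cl | starting material
14 | (S)-4-benzyl-3-(3-methylbutanoyl)oxazolidin-2-one | CC(C)CC(=O)N1[C@@H](Cc2ccccc2)COC1=O | intermediate
15 | Evans syn aldol adduct | O=C1OC[C@H](Cc2ccccc2)N1C(=O)[C@@H](C(C)C)[C@H](O)C[C@]3(CO[Si](C)(C)C(C)(C)C)O[C@@H]3CC/C(C)=C/I | intermediate
16 | C8 acetate of 15 | O=C1OC[C@H](Cc2ccccc2)N1C(=O)[C@@H](C(C)C)[C@H](OC(C)=O)C[C@]3(CO[Si](C)(C)C(C)(C)C)O[C@@H]3CC/C(C)=C/I | intermediate
17 | (2S,3R)-3-acetoxy-2-isopropyl-4-(epoxide)butanal | O=C[C@@H](C(C)C)[C@H](OC(C)=O)C[C@]1(CO[Si](C)(C)C(C)(C)C)O[C@@H]1CC/C(C)=C/I | intermediate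
18 | macrocyclic C6 alcohol, C14 OTBS | O[C@@H]1/C=C(\C)CC[C@H]2O[C@@]2(CO[Si](C)(C)C(C)(C)C)C[C@@H](OC(C)=O)[C@@H]1C(C)C | intermediate
19 | macrocyclic diacetate, C14 OTBS | CC(=O)O[C@@H]1/C=C(\C)CC[C@H]2O[C@@]2(CO[Si](C)(C)C(C)(C)C)C[C@@H](OC(C)=O)[C@@H]1C(C)C | intermediate
20 | macrocyclic diacetate, C14 free CH2OH | CC(=O)O[C@@H]1/C=C(\C)CC[C@H]2O[C@@]2(CO)C[C@@H](OC(C)=O)[C@@H]1C(C)C | intermediate
21 | (1S,3R,4S,5R,6E,10R)-1-formyl-7-methyl-4-isopropyl-11-oxabicyclo[8.1.0]undec-6-ene-3,5-diyl diacetate | CC(=O)O[C@@H]1/C=C(\C)CC[C@H]2O[C@@]2(C=O)C[C@@H](OC(C)=O)[C@@H]1C(C)C | target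

**Total steps:** 16. **Longest linear sequence:** 14 (4-pentyn-1-ol → 2 → 3 → 7 → 8 → 9 → 10 → 11 → 15 → 16 → 17 → 18 → 19 → 20 → 21).

**Three steps most likely to fail:**
1. **Step 13, NHK macrocyclisation.** Closing a strained 10-membered E-alkene ring could give poor yield or the wrong C6 epimer.
2. **Step 10, Evans aldol.** The hindered α-isopropyl imide may give low yield or dr with the sensitive β,γ-epoxy aldehyde 11.
   - Fallback: run the aldol on the epoxide-free TBS-protected allylic-ether aldehyde. Install the 1,10-epoxide after macrocyclisation by hydroxy-directed Ti/D-tartrate epoxidation of the free C14 allylic alcohol.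
3. **Step 12, imide to β-acetoxy aldehyde.** The product can eliminate to the enal or epimerise at C7, and DIBAL may attack the acetate.
   - Fallback: convert the imide to an S-ethyl thioester (EtSH, Me3Al). Reduce it to the aldehyde under neutral conditions with Et3SiH/Pd-C (Fukuyama reduction), then run the NHK at once.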